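The tetrahydrofuran ring (O1, C2–C5) is disconnected at C2–C3, the bond between the oxygen-bearing benzylic carbon C2 and the methyl-bearing C3. The key step makes this bond by 5-exo-trig closure of an α-alkoxybenzyl radical (C2) onto a terminal vinyl group, whose inner carbon becomes C3 and whose outer carbon, after hydrogen transfer, becomes the C3 methyl group; C2 and C3 are set together under control of C4 and C5. The precursor is an acyclic mixed O,S-acetal that joins two units of one protected syringaldehyde: one as an anti-crotylation product carrying C4 and C5, the other as an α-chlorobenzyl sulfide.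

Key step: step 4

Remark: with the ring numbered O1, C2–C5 the target is (2R,3S,4S,5S), that is, aryl at C2 cis to methyl at C3, the two methyls trans, methyl at C4 trans to aryl at C5, and the two aryls cis. The benzyl ether of syringaldehyde (1) is assumed to be commercially available.

Step 1
Reactants: 1 4-(benzyloxy)-3,5-dimethoxybenzaldehyde
Product: 3 (1S,2S)-1-[4-(benzyloxy)-3,5-dimethoxyphenyl]-2-methylbut-3-en-1-ol, via diisopinocampheylborinate ester 2 (not isolated)
Conditions: trans-2-butene, KOtBu, n-BuLi, THF, −78 to −45 °C; (−)-Ipc2BOMe [from (+)-α-pinene], −78 °C; BF3·OEt2; then 1, −78 °C; NaOH, H2O2, 0 °C to rt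
Reagents that add atoms: trans-2-butene, C/C=C/C
Why: Brown crotylboration: the (E)-crotylborane reacts through a closed Zimmerman–Traxler chair, so that the E geometry is translated into the anti arrangement, while the isopinocampheyl groups derived from (+)-α-pinene direct the crotyl group to the Si face of the aldehyde and so fix the absolute configuration of the later ring carbons C5 and C4 as (1S,2S) in 3.

Step 2
Reactants: 1 4-(benzyloxy)-3,5-dimethoxybenzaldehyde
Product: 4 4-(benzyloxy)-3,5-dimethoxybenzyl phenyl sulfide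
Conditions: PhSH, Et3SiH, CF3CO2H, CH2Cl2, 0 °C to rt
Reagents that add atoms: thiophenol, Sc1ccccc1
Why: Reductive thioetherification (ionic hydrogenation): acid turns the hemithioacetal of the electron-rich aldehyde into an aryl-stabilised thionium ion that Et3SiH reduces to the benzyl sulfide, with no stereocentre formed and the aryl benzyl ether expected to survive these mild conditions.

Step 3
Reactants: 4 4-(benzyloxy)-3,5-dimethoxybenzyl phenyl sulfide; 3 (1S,2S)-1-[4-(benzyloxy)-3,5-dimethoxyphenyl]-2-methylbut-3-en-1-ol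
Product: 6 (1S,2S)-1-[4-(benzyloxy)-3,5-dimethoxyphenyl]-2-methylbut-3-enyl [4-(benzyloxy)-3,5-dimethoxyphenyl](phenylsulfanyl)methyl ether (both epimers at the acetal carbon), via α-chloro sulfide 5 (not isolated)
Conditions: NCS, PhH, rt, filter; then 3, AgOTf, 2,6-di-tert-butyl-4-methylpyridine, 4 Å MS, CH2Cl2, −78 to −40 °C
Reagents that add atoms: none
Why: S-Chlorination of the sulfide by NCS and a Pummerer-type 1,2-shift give the α-chloro sulfide 5, whose AgOTf-assisted ionisation delivers a thionium ion that the hindered secondary alcohol 3 captures under base-buffered conditions (mixed O,S-acetal synthesis from α-chloro sulfides), the acetal carbon arising as an inconsequential epimer mixture because it becomes a planar radical centre in step 4.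

Step 4
Reactants: 6 (1S,2S)-1-[4-(benzyloxy)-3,5-dimethoxyphenyl]-2-methylbut-3-enyl [4-(benzyloxy)-3,5-dimethoxyphenyl](phenylsulfanyl)methyl ether
Product: 7 (2R,3S,4S,5S)-2,5-bis[4-(benzyloxy)-3,5-dimethoxyphenyl]-3,4-dimethyltetrahydrofuran
Conditions: Bu3SnH (slow addition), AIBN, PhH (5 mM), 80 °C
Reagents that add atoms: none
Why: Bu3Sn• abstracts the phenylthio group of 6 to give the planar α-alkoxybenzyl radical at C2, which adds to the inner carbon of the vinyl group (C3), and the primary radical so formed takes hydrogen from Bu3SnH, which gives the C3 methyl group and carries the chain. The closest known reaction type is the tin hydride cyclisation of α-alkoxy radicals generated from O,S- or O,Se-acetals onto alkenes (2-oxahex-5-enyl radical ring closure) to give tetrahydrofurans. The tetrahydrofuran ring closes in the 5-exo-trig mode. C3 is set by the chair-like transition state in which the C5 aryl group and the C4 methyl group, anti to each other, both lie pseudo-equatorial, so that the new methyl group comes out trans to the C4 methyl and cis to the C5 aryl; C2 is set by the preference of the aryl group on the radical carbon for the pseudo-equatorial position of the same chair, which avoids a 1,3-diaxial contact across O1 and places it cis to both the C5 aryl and the C3 methyl. The step needs ring closure to outrun reduction or fragmentation of the stabilised radical and 5-exo closure to outrun 6-endo closure; slow addition of Bu3SnH at high dilution (benzylic radicals take hydrogen from tin hydride far more slowly than the cyclised primary radical does) and the terminal, unhindered alkene should secure both.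

Step 5
Reactants: 7 (2R,3S,4S,5S)-2,5-bis[4-(benzyloxy)-3,5-dimethoxyphenyl]-3,4-dimethyltetrahydrofuran
Product: 8 4,4'-[(2R,3S,4S,5S)-3,4-dimethyltetrahydrofuran-2,5-diyl]bis(2,6-dimethoxyphenol) (CNP0217414.2)
Conditions: H2 (1 atm), Pd/C, EtOAc, rt
Reagents that add atoms: none
Why: Hydrogenolysis of the two aryl benzyl ethers on Pd/C, which under 1 atm of H2 in EtOAc should be much faster than cleavage of the hindered secondary benzylic C–O bonds of the ring, frees both phenols without touching any stereocentre.

Compound list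
1 | 4-(benzyloxy)-3,5-dimethoxybenzaldehyde | COc1cc(C=O)cc(OC)c1OCc1ccccc1 | starting material
2 | (1S,2S)-1-[4-(benzyloxy)-3,5-dimethoxyphenyl]-2-methylbut-3-enyl diisopinocampheylborinate (Ipc groups from (+)-α-pinene) | COc1cc([C@@H](OB([C@@H]2C[C@@H]3C[C@H]([C@H]2C)C3(C)C)[C@@H]2C[C@@H]3C[C@H]([C@H]2C)C3(C)C)[C@@H](C)C=C)cc(OC)c1OCc1ccccc1 | intermediate
3 | (1S,2S)-1-[4-(benzyloxy)-3,5-dimethoxyphenyl]-2-methylbut-3-en-1-ol (anti) | COc1cc([C@@H](O)[C@@H](C)C=C)cc(OC)c1OCc1ccccc1 | intermediate
4 | 4-(benzyloxy)-3,5-dimethoxybenzyl phenyl sulfide | COc1cc(CSc2ccccc2)cc(OC)c1OCc1ccccc1 | intermediate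
5 | 2-(benzyloxy)-5-[chloro(phenylsulfanyl)methyl]-1,3-dimethoxybenzene (racemic α-chloro sulfide) | COc1cc(C(Cl)Sc2ccccc2)cc(OC)c1OCc1ccccc1 | intermediate
6 | (1S,2S)-1-[4-(benzyloxy)-3,5-dimethoxyphenyl]-2-methylbut-3-enyl [4-(benzyloxy)-3,5-dimethoxyphenyl](phenylsulfanyl)methyl ether (both acetal epimers) | COc1cc([C@@H](OC(Sc2ccccc2)c2cc(OC)c(OCc3ccccc3)c(OC)c2)[C@@H](C)C=C)cc(OC)c1OCc1ccccc1 | intermediate
7 | (2R,3S,4S,5S)-2,5-bis[4-(benzyloxy)-3,5-dimethoxyphenyl]-3,4-dimethyltetrahydrofuran | COc1cc([C@H]2O[C@@H](c3cc(OC)c(OCc4ccccc4)c(OC)c3)[C@@H](C)[C@@H]2C)cc(OC)c1OCc1ccccc1 | intermediate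
8 | 4,4'-[(2R,3S,4S,5S)-3,4-dimethyltetrahydrofuran-2,5-diyl]bis(2,6-dimethoxyphenol) | COc1cc([C@H]2O[C@@H](c3cc(OC)c(O)c(OC)c3)[C@@H](C)[C@@H]2C)cc(OC)c1O | target

Total step count: 5
Longest linear sequence: 4 steps (steps 1, 3, 4, 5)

Steps most likely to fail

Step 4. The stabilised α-alkoxybenzyl radical may be reduced by the tin hydride, or may fragment to aldehyde and a benzylic radical, before it closes onto the unactivated alkene. The aryl group on the radical carbon may also take the pseudo-axial position and erode the facial selectivity at C2. The fallback sets out from 3 and comes back at 7, and makes the same C2–C3 bond with a polarity-matched acceptor. Cross-metathesis of 3 with phenyl vinyl sulfone (second-generation Hoveyda–Grubbs catalyst, CH2Cl2, 40 °C) should give (1S,2S,3E)-1-[4-(benzyloxy)-3,5-dimethoxyphenyl]-2-methyl-4-(phenylsulfonyl)but-3-en-1-ol F1. Coupling of F1 with the α-chloro sulfide 5 under the conditions of step 3 should give the corresponding O,S-acetal, (1S,2S,3E)-1-[4-(benzyloxy)-3,5-dimethoxyphenyl]-2-methyl-4-(phenylsulfonyl)but-3-enyl [4-(benzyloxy)-3,5-dimethoxyphenyl](phenylsulfanyl)methyl ether F2. With Bu3SnH and AIBN, or with Et3B and air at low temperature, the nucleophilic radical should add fast and irreversibly to the electron-poor alkene in the same chair-like 5-exo-trig mode, giving (2R,3S,4S,5S)-2,5-bis[4-(benzyloxy)-3,5-dimethoxyphenyl]-4-methyl-3-[(phenylsulfonyl)methyl]tetrahydrofuran F3. Reductive desulfonylation (Na(Hg), Na2HPO4, MeOH, −20 °C) then turns the CH2SO2Ph group into the C3 methyl group and returns to 7.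

Step 3. The very electron-rich α-chloro sulfide may chlorinate or alkylate its own aryl ring before it meets the hindered alcohol, and excess silver salt may ionise the O,S-acetal once formed and open cationic pathways onto the vinyl group. The fallback sets out from 3 and comes back at 6, and builds the acetal carbon from the carboxylic acid oxidation level. Steglich esterification of 3 with commercial 4-(benzyloxy)-3,5-dimethoxybenzoic acid (DCC, DMAP, CH2Cl2) should give (1S,2S)-1-[4-(benzyloxy)-3,5-dimethoxyphenyl]-2-methylbut-3-enyl 4-(benzyloxy)-3,5-dimethoxybenzoate F4. Reductive acetylation (iBu2AlH, CH2Cl2, −78 °C; then Ac2O, pyridine, DMAP, −78 to −20 °C) should give acetoxy[4-(benzyloxy)-3,5-dimethoxyphenyl]methyl (1S,2S)-1-[4-(benzyloxy)-3,5-dimethoxyphenyl]-2-methylbut-3-enyl ether F5. Exchange of acetate for the phenylthio group in the presence of excess thiol (PhSH, BF3·OEt2, CH2Cl2, −78 °C) returns to 6.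

Step 2. The acid, thiol and silane together may slowly remove the aryl benzyl ether, or the reaction may stall at the dithioacetal stage. The fallback sets out from 1 and comes back at 4, and separates reduction from C–S bond formation. Reduction of 1 (NaBH4, MeOH, 0 °C) should give [4-(benzyloxy)-3,5-dimethoxyphenyl]methanol F6, and treatment of F6 with PhSSPh and n-Bu3P (THF, rt) should give sulfide 4 under neutral conditions.

Further compounds
F1 | step 4 | (1S,2S,3E)-1-[4-(benzyloxy)-3,5-dimethoxyphenyl]-2-methyl-4-(phenylsulfonyl)but-3-en-1-ol | COc1cc([C@@H](O)[C@@H](C)/C=C/S(=O)(=O)c2ccccc2)cc(OC)c1OCc1ccccc1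
F2 | step 4 | (1S,2S,3E)-1-[4-(benzyloxy)-3,5-dimethoxyphenyl]-2-methyl-4-(phenylsulfonyl)but-3-enyl [4-(benzyloxy)-3,5-dimethoxyphenyl](phenylsulfanyl)methyl ether (both acetal epimers) | COc1cc([C@@H](OC(Sc2ccccc2)c2cc(OC)c(OCc3ccccc3)c(OC)c2)[C@@H](C)/C=C/S(=O)(=O)c2ccccc2)cc(OC)c1OCc1ccccc1
F3 | step 4 | (2R,3S,4S,5S)-2,5-bis[4-(benzyloxy)-3,5-dimethoxyphenyl]-4-methyl-3-[(phenylsulfonyl)methyl]tetrahydrofuran | COc1cc([C@H]2O[C@@H](c3cc(OC)c(OCc4ccccc4)c(OC)c3)[C@@H](CS(=O)(=O)c3ccccc3)[C@@H]2C)cc(OC)c1OCc1ccccc1
F4 | step 3 | (1S,2S)-1-[4-(benzyloxy)-3,5-dimethoxyphenyl]-2-methylbut-3-enyl 4-(benzyloxy)-3,5-dimethoxybenzoate | COc1cc([C@@H](OC(=O)c2cc(OC)c(OCc3ccccc3)c(OC)c2)[C@@H](C)C=C)cc(OC)c1OCc1ccccc1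
F5 | step 3 | acetoxy[4-(benzyloxy)-3,5-dimethoxyphenyl]methyl (1S,2S)-1-[4-(benzyloxy)-3,5-dimethoxyphenyl]-2-methylbut-3-enyl ether (both acetal epimers) | COc1cc([C@@H](OC(OC(C)=O)c2cc(OC)c(OCc3ccccc3)c(OC)c2)[C@@H](C)C=C)cc(OC)c1OCc1ccccc1
F6 | step 2 | [4-(benzyloxy)-3,5-dimethoxyphenyl]methanol | COc1cc(CO)cc(OC)c1OCc1ccccc1
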